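Slowness was the plain feature of the green run: L climbed for hours and then stopped, which I read as the crossing of X into solution being the rate-limiting step.

common to all: X 140 mM (held); Z 100 mM
- green: E 1.5 M; run made earlier
- flask: E 3.0 M; time 30 h

green run (percent of the E charged)

| time / h | L / % |
|---|---|
| 6.00 | 48.5 |
| 12.0 | 83.3 |
| 20.0 | 90.3 |
| 25.0 | 90.0 |
| 30.0 | 91.1 |

(scatter of a reading: 0.5 percentage points)

- at the start none of X is in solution
- G is what X becomes in solution

- summer: doubling the saturation concentration of X, all else as stated
- winter: doubling the amount of Z, all else as stated
- noon: doubling the transfer coefficient of X, all else as stated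

* L at 30 h, in percent of the E charged
* concentration of G in solution at 8.0 h, in percent of saturation
* the change that raises the amount of L at 30 h, in percent of the E charged most ("none" if none brings more than 2 percentage points) (summer / winter / noon / none)
* amount of L at 30 h, in percent of the E charged, after summer

The green run turned 48.5 % of its charge into L by 6.00 h, which I read as 12.4 h for its whole charge. The flask holds twice that E under the same X and Z, so I reckoned 24.7 h for it: this is the feed time, the hours a steady supply takes to carry a whole charge of E into L. The last green readings left 9.53 % of that charge unaccounted for. The flask's feed time is shorter than the asked 30 h, so I expected it to stop before then, and if the missing fraction grew in step with feed time, L would stand at 80.9 %.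

The forecast gave 83 %, higher than my figure, with G at 12 % of saturation at 8.0 h, summer as the best change, and 89 % after it. On the loss it said: “If it is a gas-free drain on E, the longer exposure lowers the yield”.

The flask gave 76.0 % of L at 30 h, G at 9.40 % of saturation at 8.0 h, summer as the best change, and 85.6 % after it.

    E + G + Z → Z + L (k = 0.988 L² mol⁻² min⁻¹)
    X ⇌ G, rate k2*(csat - [G]) (kL = 0.0181 min⁻¹)
    E + L → D (k = 2.48 × 10⁻⁴ L mol⁻¹ min⁻¹)

At 30.0 h the flask held E at 0 % and D at 24.0 % of the charge, each D counted with both its E, more than the 19.1 % my scaling gave. A neighbour flask with 1.2 M of E has a feed time of 9.90 h, the same scaling gives it 92.4 % of L, and at 30.0 h it held 93.5 %.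

(The runs come from a simulation from invented constants; scatter was added.)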